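# Total synthesis of luzonoid D: route proposal

**Assumptions (one line each)**
- Iridoid numbering is used throughout: C1 (acetal), O2, C3, C4, C5, C6, C7, C8, C9, with C10 on C8 and C11 on C4; β is the face of H-5/H-9.
- The target is read as 1S,5S,7S,8R,9S: 1β-O-isovaleryl, 7β-OH, 8α-OH, 8β-CH2O-(Z)-p-coumaroyl.
- The isothiourea antipode that acylates the (R)-lactol is taken to be (S)-BTM; if the sense is reversed, (R)-BTM is used (both are commercial).
- tert-Butyl buta-2,3-dienoate is treated as a catalogue compound.

## Retrosynthetic overview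
1. Luzonoid D ⇒ C4 enol triflate (C11 added last by Stille hydroxymethylation) ⇒ 7β,8β-epoxy (Z)-coumarate, opened at C8 with participation of the C10 ester to give the 7β,8α-diol.
2. Epoxy ester ⇒ C10 allylic alcohol ⇒ C8 enoate / C4 ketone bicycle from a phosphine-catalysed [3+2] annulation of an allenoate onto a pyranone (cyclopentane ring formed second).
3. Pyranone (S)-isovalerate ⇒ furfuryl alcohol by oxidative dearomatization (pyran ring formed first), with a dynamic kinetic acylation that installs the natural C1 ester and the only external stereochemical input.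
4. (Z)-p-Coumaric acid ⇐ (E)-p-coumaric acid by photoisomerization.

## Forward route

**Step 1**
- Reactants: 1 furfuryl alcohol; 3 isovaleric anhydride (via lactol 2, 6-hydroxy-2H-pyran-3(6H)-one, not isolated)
- Product: 4 (S)-5-oxo-5,6-dihydro-2H-pyran-2-yl 3-methylbutanoate
- Conditions: O2, TPP (cat.), hν, CH2Cl2, −78 °C; Me2S, −78 → 0 °C; then 3, (S)-BTM (5 mol %), i-Pr2NEt, −20 °C (one pot)
- Reagents that add atoms: dioxygen, O=O (one O retained); isovaleric anhydride (3), CC(C)CC(=O)OC(=O)CC(C)C
- Why: Proposed new method: singlet-oxygen [4+2] on the furan and sulfide reduction (photo-Achmatowicz) dearomatize 1 to lactol 2, which racemizes by ring opening/closing while the chiral acyl-isothiouronium acylates only the (R)-lactol, so all material funnels to (S)-4 with C1 set as its natural ester; the closest known chemistry is the Achmatowicz rearrangement followed by isothiourea-catalysed dynamic kinetic asymmetric acylation of the lactol, here telescoped and run with isovaleric anhydride at low temperature to suppress oxidopyrylium formation.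

**Step 2**
- Reactants: 4 (S)-pyranone isovalerate; 5 tert-butyl buta-2,3-dienoate
- Product: 6 tert-butyl (1S,5S,9S)-1-(3-methylbutanoyloxy)-4-oxo-1,3,4,5,6,9-hexahydrocyclopenta[c]pyran-8-carboxylate (iridoid numbering; C7=C8, cis-fused)
- Conditions: PPh3 (10 mol %), toluene, rt → 50 °C
- Reagents that add atoms: tert-butyl buta-2,3-dienoate (5), C=C=CC(=O)OC(C)(C)C
- Why: Lu phosphine-catalysed allenoate–enone [3+2] annulation; the zwitterion α-carbon adds to the enone β-carbon (C9) anti to the pseudo-axial C1 acyloxy group and closure at C5 is necessarily cis, setting H-5/H-9 β (syn to 1-O) with the ester on C8.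

**Step 3**
- Reactants: 6
- Product: 7 tert-butyl (1S,5S,9S)-1-(3-methylbutanoyloxy)-4-(trifluoromethylsulfonyloxy)-1,5,6,9-tetrahydrocyclopenta[c]pyran-8-carboxylate (C3=C4 enol triflate)
- Conditions: KHMDS (1.05 equiv), THF, −78 °C; PhNTf2, −78 → −20 °C
- Reagents that add atoms: N-phenyl-bis(trifluoromethanesulfonimide), O=S(=O)(N(c1ccccc1)S(=O)(=O)C(F)(F)F)C(F)(F)F
- Why: Kinetic enolization with a bulky amide removes the unhindered, oxygen-acidified C3–H and not the ring-fusion C5–H, and O-triflation gives the C3=C4 enol triflate, which also masks the ketone for the hydride step (enol triflate formation).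

**Step 4**
- Reactants: 7
- Product: 8 (1S,5S,9S)-1-(3-methylbutanoyloxy)-4-(trifluoromethylsulfonyloxy)-1,5,6,9-tetrahydrocyclopenta[c]pyran-8-carboxylic acid
- Conditions: TFA/CH2Cl2 (1:4), 0 °C → rt
- Reagents that add atoms: none
- Why: Acidolysis (E1 loss of isobutene) of the tert-butyl ester; the acyloxy acetal and the electron-poor enol triflate tolerate anhydrous TFA and no stereocentre is touched.

**Step 5**
- Reactants: 8
- Product: 9 (1S,5S,9S)-8-(hydroxymethyl)-4-(trifluoromethylsulfonyloxy)-1,5,6,9-tetrahydrocyclopenta[c]pyran-1-yl 3-methylbutanoate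
- Conditions: i-BuOCOCl, NMM, THF, −15 °C; then NaBH4, THF/H2O, −15 → 0 °C
- Reagents that add atoms: none
- Why: Mixed carbonic anhydride/borohydride reduction; the anhydride is far more electrophilic than the isovalerate or the triflate, so only C10 is reduced (1,2) to the allylic alcohol.

**Step 6**
- Reactants: 9
- Product: 10 (1S,5S,7S,8S,9S)-7β,8β-epoxy-8-(hydroxymethyl)-4-(trifluoromethylsulfonyloxy)-1,5,6,7,8,9-hexahydrocyclopenta[c]pyran-1-yl 3-methylbutanoate
- Conditions: VO(acac)2 (3 mol %), t-BuOOH (decane), CH2Cl2, 0 °C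
- Reagents that add atoms: tert-butyl hydroperoxide, CC(C)(C)OO
- Why: Hydroxyl-directed vanadium epoxidation touches only the allylic-alcohol alkene and delivers oxygen to the convex β-face (syn to H-5/H-9), setting C7 (O β) and placing C10 temporarily α at C8.

**Step 7**
- Reactants: 11 (E)-p-coumaric acid
- Product: 12 (Z)-p-coumaric acid
- Conditions: hν (365 nm), MeOH, rt; chromatographic separation, E-isomer recycled
- Reagents that add atoms: none
- Why: Direct E→Z photoisomerization of a cinnamic acid to the photostationary mixture, from which the Z-acid is separated.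

**Step 8**
- Reactants: 10 epoxy alcohol; 12 (Z)-p-coumaric acid
- Product: 13 (1S,5S,7S,8S,9S)-7β,8β-epoxy-8-{[(Z)-3-(4-hydroxyphenyl)prop-2-enoyl]oxymethyl}-4-(trifluoromethylsulfonyloxy)-1,5,6,7,8,9-hexahydrocyclopenta[c]pyran-1-yl 3-methylbutanoate
- Conditions: PPh3, DIAD, THF, 0 °C, dark
- Reagents that add atoms: (Z)-p-coumaric acid (12), OC(=O)/C=C\c1ccc(O)cc1
- Why: Mitsunobu esterification at primary C10; the carboxylic acid (pKa about 4.5) is engaged in preference to the phenol (pKa about 10), and the neutral conditions preserve the epoxide, the acyl acetal and the Z-alkene.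

**Step 9**
- Reactants: 13
- Product: 14 (1S,5S,7S,8R,9S)-7β,8α-dihydroxy-8-{[(Z)-3-(4-hydroxyphenyl)prop-2-enoyl]oxymethyl}-4-(trifluoromethylsulfonyloxy)-1,5,6,7,8,9-hexahydrocyclopenta[c]pyran-1-yl 3-methylbutanoate
- Conditions: CSA (20 mol %), MeCN/H2O (10:1), 0 °C → rt, dark
- Reagents that add atoms: water, O
- Why: Anchimerically assisted epoxide opening; the C10 ester carbonyl attacks the protonated epoxide at C8 from the α-face (five-membered 1,3-dioxolan-2-ylium, inversion at C8), and hydrolysis returns the acyl group to the primary O-10, giving 8α-OH with C10 β and leaving the 7β C–O bond untouched.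

**Step 10**
- Reactants: 14; 15 (tributylstannyl)methanol
- Product: 16 luzonoid D
- Conditions: Pd(PPh3)4 (10 mol %), LiCl, 1,4-dioxane, 80 °C, dark
- Reagents that add atoms: (tributylstannyl)methanol (15), CCCC[Sn](CCCC)(CCCC)CO
- Why: Stille (Kosugi–Migita) hydroxymethylation of the enol triflate under neutral conditions installs C11 as the free alcohol on the C3=C4 enol ether without touching the esters, the diol or any stereocentre.

## Compound list
1 | furfuryl alcohol | OCc1ccco1 | starting material
2 | 6-hydroxy-2H-pyran-3(6H)-one (racemic, equilibrating lactol; not isolated) | OC1OCC(=O)C=C1 | intermediate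
3 | isovaleric (3-methylbutanoic) anhydride | CC(C)CC(=O)OC(=O)CC(C)C | starting material
4 | (S)-5-oxo-5,6-dihydro-2H-pyran-2-yl 3-methylbutanoate | CC(C)CC(=O)O[C@@H]1OCC(=O)C=C1 | intermediate
5 | tert-butyl buta-2,3-dienoate | C=C=CC(=O)OC(C)(C)C | starting material
6 | (1S,5S,9S) C4-ketone, C7=C8 tert-butyl enoate, 1β-isovalerate | CC(C)CC(=O)O[C@@H]1OCC(=O)[C@H]2CC=C(C(=O)OC(C)(C)C)[C@@H]12 | intermediate
7 | (1S,5S,9S) C3=C4 enol triflate, tert-butyl enoate | CC(C)CC(=O)O[C@@H]1OC=C(OS(=O)(=O)C(F)(F)F)[C@H]2CC=C(C(=O)OC(C)(C)C)[C@@H]12 | intermediate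
8 | (1S,5S,9S) enol triflate, C8 carboxylic acid | CC(C)CC(=O)O[C@@H]1OC=C(OS(=O)(=O)C(F)(F)F)[C@H]2CC=C(C(=O)O)[C@@H]12 | intermediate
9 | (1S,5S,9S) enol triflate, C10 allylic alcohol | CC(C)CC(=O)O[C@@H]1OC=C(OS(=O)(=O)C(F)(F)F)[C@H]2CC=C(CO)[C@@H]12 | intermediate
10 | (1S,5S,7S,8S,9S) 7β,8β-epoxy-10-ol, enol triflate | CC(C)CC(=O)O[C@@H]1OC=C(OS(=O)(=O)C(F)(F)F)[C@H]2C[C@@H]3O[C@]3(CO)[C@@H]12 | intermediate
11 | (E)-p-coumaric acid | OC(=O)/C=C/c1ccc(O)cc1 | starting material
12 | (Z)-p-coumaric acid | OC(=O)/C=C\c1ccc(O)cc1 | intermediate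
13 | (1S,5S,7S,8S,9S) 7β,8β-epoxy-10-O-(Z)-p-coumaroyl, enol triflate | CC(C)CC(=O)O[C@@H]1OC=C(OS(=O)(=O)C(F)(F)F)[C@H]2C[C@@H]3O[C@]3(COC(=O)/C=C\c4ccc(O)cc4)[C@@H]12 | intermediate
14 | (1S,5S,7S,8R,9S) 7β,8α-diol, 10-O-(Z)-p-coumaroyl, enol triflate | CC(C)CC(=O)O[C@@H]1OC=C(OS(=O)(=O)C(F)(F)F)[C@H]2C[C@H](O)[C@](O)(COC(=O)/C=C\c3ccc(O)cc3)[C@@H]12 | intermediate
15 | (tributylstannyl)methanol | CCCC[Sn](CCCC)(CCCC)CO | starting material
16 | luzonoid D | CC(C)CC(=O)O[C@@H]1OC=C(CO)[C@H]2C[C@H](O)[C@](O)(COC(=O)/C=C\c3ccc(O)cc3)[C@@H]12 | target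

## Summary
- Total steps: 10
- Longest linear sequence: 9 (steps 1–6, 8–10)
- No protecting groups are used; stereocentres are set at C1 (step 1), C5/C9 (step 2), C7 (step 6) and C8 (steps 6 and 9).

**Three steps most likely to fail, each with a fallback that changes the approach**
1. **Step 1** (one-pot dearomatization / dynamic kinetic acylation): risks are low ee, the wrong acylation sense, or base-induced oxidopyrylium loss of the ester. Fallback: make the racemic Boc carbonate of lactol 2 (standard NBS Achmatowicz, then Boc2O) and set C1 by Pd(0)/chiral-diphosphine dynamic kinetic asymmetric allylic substitution with isovaleric acid (π-allyl route instead of acyl transfer).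
2. **Step 3** (regioselective enol triflate): the risk is competing enolization toward C5. Fallback: avoid enolates altogether by methylenating the C4 ketone of 6 and carrying the exocyclic alkene as the ketone mask, then convert it at the end into the C3=C4–CH2OH unit by epoxidation and epoxide → allylic alcohol isomerization.
3. **Step 9** (ester-assisted epoxide opening): risks are Z→E scrambling in the acyloxonium ion, water attack at C7, or fragmentation of a free C8 cation. Fallback: esterify 10 with 3-(4-hydroxyphenyl)propiolic acid instead, so the participating ester has no alkene geometry to lose, carry the alkynoate through steps 9 and 10, and create the Z-alkene last by Lindlar semi-hydrogenation.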